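**Plan** (carotenoid locants: cyclohexene ring C1′–C6′, chain C7′…C15′–C15…C9, dihydrofuran ring O–C5–C6=C7–C8)
1. Cuts: C12–C13 last; then C14′–C15′ and C10′–C11′ together with the C–CH3 bonds at C13′ and C9′; on the other half C11=C12, the O–C8 ring bond, C8–H and C8–C9.
2. Enabling feature: on the cyclohexene side the E trisubstituted alkene C9′=C10′ (methyl on C9′), flanked by C7′=C8′, is the syn adduct of CH3 and a metal across the terminal alkyne C9′≡C10′ of an ionone-derived enyne; C13′=C14′ repeats the pattern.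
3. Forward, first half: (R)-α-ionone → enyne → two rounds of methylalumination/Negishi coupling → C24 pentaenyne with a methyl-capped C13≡C14 alkyne.
4. Forward, second half: β-cyclocitral → epoxy alkyne → enyne → allenol; the only ring formed, the dihydrofuran, closes by 5-endo attack of the C5 hydroxyl on C8; then enal and iododiene; hydrozirconation/Negishi coupling joins the halves at C12–C13.
5. Stereochemistry: C6′ comes with (R)-α-ionone; C5 from a Sharpless epoxidation; C8 from anti SN2′ hydride delivery to the alkynyl oxirane followed by axis-to-centre transfer; all E alkenes from syn carbo- or hydrometalation and stereoretentive couplings.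

Key step: step 4

Remark: enantiopure (R)-α-ionone is taken as a purchasable material (otherwise obtained from the racemate by a known resolution).

**Route**

Step 1
Reactants: 1 (R)-α-ionone
Product: 3 (6R)-6-[(1E)-but-1-en-3-yn-1-yl]-1,5,5-trimethylcyclohex-1-ene, via dienyl diethyl phosphate 2 (not isolated)
Conditions: LiN(i-Pr)2 (1.05 equiv), THF, −78 °C; ClP(O)(OEt)2, −78 °C to rt; LiN(i-Pr)2 (2.3 equiv), −78 °C to rt; aq. NH4Cl
Reagents that add atoms: none
Why: Kinetic deprotonation of the methyl group, O-phosphorylation and base-induced loss of diethyl phosphate from the 2-phosphoryloxy diene (enol phosphate elimination to a terminal alkyne) should give the enyne, the hindered C6′–H between quaternary C1′ and C5′ being kinetically far less accessible than the CH3 and vinyl protons, so C6′ should stay R.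

Step 2
Reactants: 4 acetylene
Product: 5 (E)-1-bromo-2-iodoethene
Conditions: IBr, 48% aq. HBr, 0 °C
Reagents that add atoms: iodine monobromide, BrI
Why: Electrophilic anti addition of I–Br to acetylene through an iodonium ion opened by bromide should give the E dihaloethene.

Step 3
Reactants: 6 trimethylsilylacetylene; 5 (E)-1-bromo-2-iodoethene
Product: 8 (E)-1-bromo-4-(trimethylsilyl)but-1-en-3-yne, via silylethynylzinc bromide 7 (not isolated)
Conditions: n-BuLi, THF, −78 °C; ZnBr2, 0 °C; then 5, Pd(PPh3)4 (2 mol%), 0 °C to rt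
Reagents that add atoms: none
Why: Negishi alkynylation in which zerovalent palladium inserts into C–I far faster than into C–Br, so a single alkynyl group is introduced with retention of the E geometry.

Step 4
Reactants: 3 (6R)-enyne; 9 trimethylaluminium; 8 (E)-1-bromo-4-(trimethylsilyl)but-1-en-3-yne
Product: 11 trimethyl{(3E,5E,7E)-6-methyl-8-[(1R)-2,6,6-trimethylcyclohex-2-en-1-yl]octa-3,5,7-trien-1-yn-1-yl}silane, via dienyl dimethylalane 10 (not isolated)
Conditions: 9 (2 equiv), Cp2ZrCl2 (0.5 equiv), ClCH2CH2Cl, rt; volatiles removed in vacuo; then 8, ZnCl2 (0.3 equiv), Pd(PPh3)4 (5 mol%), THF, rt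
Reagents that add atoms: trimethylaluminium (9), C[Al](C)C
Why: A methylzirconocene–aluminium species adds CH3 and metal syn across the terminal alkyne of 3, methyl to the internal carbon C9′ and aluminium to C10′, giving the E alkenylalane 10; transfer through zinc to palladium and oxidative addition of the C–Br bond of 8 then form C10′–C11′ with retention at both alkenes. The closest known reaction type is the zirconium-catalysed methylalumination of conjugated terminal enynes followed by palladium/zinc-mediated Negishi alkenyl–alkenyl coupling. No ring is closed and no stereocentre is created; the two new E alkenes follow from syn addition and stereoretentive coupling. The step needs regio- and syn-selective carbometalation, secured by the terminal alkyne conjugated to C7′=C8′, and exclusive reaction at C–Br, secured by the silyl cap that keeps the alkyne of 8 inert and by THF, which stops carbometalation before 8 is added. C6′ should be untouched because neither a base nor an enolisable carbonyl is present.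

Step 5
Reactants: 11 silyl trienyne
Product: 12 (6R)-1,5,5-trimethyl-6-[(1E,3E,5E)-3-methylocta-1,3,5-trien-7-yn-1-yl]cyclohex-1-ene
Conditions: K2CO3, MeOH/THF, rt
Reagents that add atoms: none
Why: Methoxide-mediated protodesilylation of the alkynylsilane should free the terminal alkyne without touching the triene or C6′.

Step 6
Reactants: 13 1-propynylmagnesium bromide; 5 (E)-1-bromo-2-iodoethene
Product: 15 (E)-1-bromopent-1-en-3-yne, via propynylzinc bromide 14 (not isolated)
Conditions: ZnBr2, THF, 0 °C; then 5, Pd(PPh3)4 (2 mol%), 0 °C to rt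
Reagents that add atoms: none
Why: The same Negishi monoalkynylation as in step 3, selective for the C–I bond and stereoretentive.

Step 7
Reactants: 12 terminal trienyne; 9 trimethylaluminium; 15 (E)-1-bromopent-1-en-3-yne
Product: 17 (6R)-6-[(1E,3E,5E,7E,9E)-3,7-dimethyltrideca-1,3,5,7,9-pentaen-11-yn-1-yl]-1,5,5-trimethylcyclohex-1-ene, via tetraenyl dimethylalane 16 (not isolated)
Conditions: 9 (2 equiv), Cp2ZrCl2 (0.5 equiv), ClCH2CH2Cl, rt; volatiles removed in vacuo; then 15, ZnCl2 (0.3 equiv), Pd(PPh3)4 (5 mol%), THF, rt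
Reagents that add atoms: trimethylaluminium (9), C[Al](C)C
Why: A second zirconium-catalysed methylalumination puts CH3 on C13′ and aluminium on C14′ by syn addition, and Negishi coupling at the C–Br bond of 15 forms C14′–C15′ with retention, the internal alkyne of 15 being inert once the mixture is in THF.

Step 8
Reactants: 18 β-cyclocitral
Product: 19 β-cyclogeraniol
Conditions: NaBH4, MeOH, 0 °C
Reagents that add atoms: none
Why: Borohydride 1,2-reduction of the hindered enal gives the allylic alcohol needed for directed epoxidation.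

Step 9
Reactants: 19 β-cyclogeraniol
Product: 20 [(1R,6R)-2,2,6-trimethyl-7-oxabicyclo[4.1.0]heptan-1-yl]methanol
Conditions: Ti(Oi-Pr)4 (10 mol%), D-(−)-diethyl tartrate (12 mol%), t-BuOOH, 4 Å MS, CH2Cl2, −20 °C
Reagents that add atoms: tert-butyl hydroperoxide, CC(C)(C)OO
Why: Katsuki–Sharpless asymmetric epoxidation in which the titanium–D-(−)-tartrate complex delivers oxygen to one face of the tetrasubstituted allylic alcohol, setting C5 (R) and C6 together.

Step 10
Reactants: 20 epoxy alcohol
Product: 21 (1S,6R)-2,2,6-trimethyl-7-oxabicyclo[4.1.0]heptane-1-carbaldehyde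
Conditions: Dess–Martin periodinane, pyridine, CH2Cl2, 0 °C to rt
Reagents that add atoms: none
Why: Buffered Dess–Martin oxidation of the neopentyl-type primary alcohol should give an aldehyde that has no α-hydrogen and therefore cannot epimerise.

Step 11
Reactants: 21 epoxy aldehyde
Product: 22 (1R,6R)-1-ethynyl-2,2,6-trimethyl-7-oxabicyclo[4.1.0]heptane
Conditions: dimethyl (1-diazo-2-oxopropyl)phosphonate, K2CO3, MeOH, 0 °C to rt
Reagents that add atoms: dimethyl (1-diazo-2-oxopropyl)phosphonate, CC(=O)C(=[N+]=[N-])P(=O)(OC)OC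
Why: Seyferth–Gilbert homologation with the Ohira–Bestmann reagent converts the non-enolisable aldehyde into the terminal alkyne (C7≡C8) through a vinylidene 1,2-shift under conditions that leave the oxirane intact.

Step 12
Reactants: 23 but-2-yn-1-ol
Product: 24 tert-butyl(but-2-yn-1-yloxy)dimethylsilane
Conditions: t-BuMe2SiCl, imidazole, CH2Cl2, rt
Reagents that add atoms: tert-butyldimethylsilyl chloride, CC(C)(C)[Si](C)(C)Cl
Why: Standard silylation masks the hydroxyl so that the following hydrozirconation is governed by sterics and not by an alkoxide.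

Step 13
Reactants: 24 butynyl silyl ether
Product: 26 tert-butyl{[(2E)-3-iodobut-2-en-1-yl]oxy}dimethylsilane, via butenylzirconocene chloride 25 (not isolated)
Conditions: Cp2Zr(H)Cl (1.3 equiv), THF, rt to 40 °C; then I2, 0 °C
Reagents that add atoms: iodine, II
Why: Hydrozirconation adds Zr–H syn across the alkyne with zirconium settling on the methyl-bearing carbon remote from the silyloxymethyl group, and iodinolysis with retention gives the E iodide.

Step 14
Reactants: 22 epoxy alkyne; 26 (E)-vinyl iodide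
Product: 27 tert-butyldimethyl{[(2E)-3-methyl-5-[(1R,6R)-2,2,6-trimethyl-7-oxabicyclo[4.1.0]heptan-1-yl]pent-2-en-4-yn-1-yl]oxy}silane
Conditions: Pd(PPh3)4 (5 mol%), CuI (10 mol%), i-Pr2NH, THF, rt
Reagents that add atoms: none
Why: Sonogashira coupling joins C8 to C9 with retention of the E geometry, oxidative addition to the vinyl iodide being much faster than ionisation of the hindered tetrasubstituted propargylic oxirane.

Step 15
Reactants: 27 epoxy enyne
Product: 29 (1R)-2-[(3E)-5-hydroxy-3-methylpenta-1,3-dien-1-ylidene]-1,3,3-trimethylcyclohexan-1-ol with S allene axis, via bis-silyl allenol 28 (not isolated)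
Conditions: CuCl (5 mol%), NaOt-Bu (5 mol%), IPr·HCl (5 mol%), (EtO)2MeSiH (3 equiv), toluene, 0 °C to rt; then n-Bu4NF, THF, rt
Reagents that add atoms: none
Why: Copper hydride formed from CuCl, NaOt-Bu, the carbene IPr and the silane adds syn across the alkyne (H to C8, Cu to C7) and the alkenylcopper expels the oxirane oxygen anti-periplanar (SN2′ reduction of a propargylic oxirane), so hydride enters anti to the C6–O bond and fixes the allene axis, after which fluoride cleaves both silyl ethers.

Step 16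
Reactants: 29 allenic diol
Product: 30 (2E)-3-[(2R,7aR)-4,4,7a-trimethyl-2,4,5,6,7,7a-hexahydro-1-benzofuran-2-yl]but-2-en-1-ol
Conditions: AgNO3 (20 mol%), CaCO3, acetone/H2O, rt, dark
Reagents that add atoms: none
Why: Silver-catalysed 5-endo cycloisomerisation of the α-hydroxyallene, in which the C5 hydroxyl attacks the metal-activated C7=C8 bond in the plane of the C6 substituents, so the allene axis is transferred to C8 with H8 cis to the C5 methyl (8R) while C5 is unchanged.

Step 17
Reactants: 30 furanoid allylic alcohol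
Product: 31 (2E)-3-[(2R,7aR)-4,4,7a-trimethyl-2,4,5,6,7,7a-hexahydro-1-benzofuran-2-yl]but-2-enal
Conditions: MnO2 (20 equiv), CH2Cl2, rt
Reagents that add atoms: none
Why: Manganese dioxide oxidises only the primary allylic alcohol and, being neutral, should not epimerise C8, which is γ to the new aldehyde.

Step 18
Reactants: 31 furanoid enal
Product: 32 (2R,7aR)-2-[(2E,4E)-5-iodopenta-2,4-dien-2-yl]-4,4,7a-trimethyl-2,4,5,6,7,7a-hexahydro-1-benzofuran
Conditions: CrCl2 (6 equiv), CHI3 (2 equiv), THF, 0 °C, dark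
Reagents that add atoms: iodoform, IC(I)I
Why: Takai olefination with the geminal dichromium species from CHI3 and CrCl2 converts the enal into the E iodoalkene (C11=C12) under non-basic conditions.

Step 19
Reactants: 17 C24 pentaenyne; 32 iododiene
Product: 34 (5R,8R,6′R)-5,8-epoxy-5,8-dihydro-β,ε-carotene, via C13 alkenylzirconocene chloride 33 (not isolated)
Conditions: Cp2Zr(H)Cl (1.5 equiv), THF, rt to 40 °C; then ZnCl2 (0.5 equiv), 32, Pd(PPh3)4 (5 mol%), THF, rt, dark
Reagents that add atoms: none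
Why: Hydrozirconation of the methyl-capped alkyne places zirconium on C13 (the methyl-bearing carbon, away from the polyenyl group) by syn addition, and zinc-assisted Negishi coupling with the iododiene forms C12–C13 with retention at both partners, completing the all-E chain without acid, base or aluminium reagents near the dihydrofuran.

**Compound list**

1 | (R)-α-ionone, (3E)-4-[(1R)-2,6,6-trimethylcyclohex-2-en-1-yl]but-3-en-2-one | CC1=CCCC(C)(C)[C@H]1/C=C/C(C)=O | starting material
2 | diethyl (3E)-4-[(1R)-2,6,6-trimethylcyclohex-2-en-1-yl]buta-1,3-dien-2-yl phosphate | CC1=CCCC(C)(C)[C@H]1/C=C/C(=C)OP(=O)(OCC)OCC | intermediate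
3 | (6R)-6-[(1E)-but-1-en-3-yn-1-yl]-1,5,5-trimethylcyclohex-1-ene | CC1=CCCC(C)(C)[C@H]1/C=C/C#C | intermediate
4 | acetylene | C#C | starting material
5 | (E)-1-bromo-2-iodoethene | Br/C=C/I | intermediate
6 | trimethylsilylacetylene | C#C[Si](C)(C)C | starting material
7 | bromo[(trimethylsilyl)ethynyl]zinc | C[Si](C)(C)C#C[Zn]Br | intermediate
8 | (E)-1-bromo-4-(trimethylsilyl)but-1-en-3-yne | Br/C=C/C#C[Si](C)(C)C | intermediate
9 | trimethylaluminium | C[Al](C)C | starting material
10 | dimethyl{(1E,3E)-2-methyl-4-[(1R)-2,6,6-trimethylcyclohex-2-en-1-yl]buta-1,3-dien-1-yl}alane | CC1=CCCC(C)(C)[C@H]1/C=C/C(C)=C/[Al](C)C | intermediate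
11 | trimethyl{(3E,5E,7E)-6-methyl-8-[(1R)-2,6,6-trimethylcyclohex-2-en-1-yl]octa-3,5,7-trien-1-yn-1-yl}silane | CC1=CCCC(C)(C)[C@H]1/C=C/C(C)=C/C=C/C#C[Si](C)(C)C | intermediate
12 | (6R)-1,5,5-trimethyl-6-[(1E,3E,5E)-3-methylocta-1,3,5-trien-7-yn-1-yl]cyclohex-1-ene | CC1=CCCC(C)(C)[C@H]1/C=C/C(C)=C/C=C/C#C | intermediate
13 | 1-propynylmagnesium bromide | CC#C[Mg]Br | starting material
14 | bromo(prop-1-yn-1-yl)zinc | CC#C[Zn]Br | intermediate
15 | (E)-1-bromopent-1-en-3-yne | Br/C=C/C#CC | intermediate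
16 | dimethyl{(1E,3E,5E,7E)-2,6-dimethyl-8-[(1R)-2,6,6-trimethylcyclohex-2-en-1-yl]octa-1,3,5,7-tetraen-1-yl}alane | CC1=CCCC(C)(C)[C@H]1/C=C/C(C)=C/C=C/C(C)=C/[Al](C)C | intermediate
17 | (6R)-6-[(1E,3E,5E,7E,9E)-3,7-dimethyltrideca-1,3,5,7,9-pentaen-11-yn-1-yl]-1,5,5-trimethylcyclohex-1-ene | CC1=CCCC(C)(C)[C@H]1/C=C/C(C)=C/C=C/C(C)=C/C=C/C#CC | intermediate
18 | β-cyclocitral, 2,6,6-trimethylcyclohex-1-ene-1-carbaldehyde | CC1=C(C=O)C(C)(C)CCC1 | starting material
19 | β-cyclogeraniol, (2,6,6-trimethylcyclohex-1-en-1-yl)methanol | CC1=C(CO)C(C)(C)CCC1 | intermediate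
20 | [(1R,6R)-2,2,6-trimethyl-7-oxabicyclo[4.1.0]heptan-1-yl]methanol (5R,6R in carotenoid locants) | OC[C@@]12O[C@]1(C)CCCC2(C)C | intermediate
21 | (1S,6R)-2,2,6-trimethyl-7-oxabicyclo[4.1.0]heptane-1-carbaldehyde | O=C[C@@]12O[C@]1(C)CCCC2(C)C | intermediate
22 | (1R,6R)-1-ethynyl-2,2,6-trimethyl-7-oxabicyclo[4.1.0]heptane | C#C[C@@]12O[C@]1(C)CCCC2(C)C | intermediate
23 | but-2-yn-1-ol | CC#CCO | starting material
24 | tert-butyl(but-2-yn-1-yloxy)dimethylsilane | CC#CCO[Si](C)(C)C(C)(C)C | intermediate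
25 | [(2E)-4-(tert-butyldimethylsilyloxy)but-2-en-2-yl]chlorobis(cyclopentadienyl)zirconium | CC(C)(C)[Si](C)(C)OC/C=C(C)/[Zr](Cl)(C1C=CC=C1)C1C=CC=C1 | intermediate
26 | tert-butyl{[(2E)-3-iodobut-2-en-1-yl]oxy}dimethylsilane | CC(C)(C)[Si](C)(C)OC/C=C(C)/I | intermediate
27 | tert-butyldimethyl{[(2E)-3-methyl-5-[(1R,6R)-2,2,6-trimethyl-7-oxabicyclo[4.1.0]heptan-1-yl]pent-2-en-4-yn-1-yl]oxy}silane | CC(C)(C)[Si](C)(C)OC/C=C(C)/C#C[C@@]12O[C@]1(C)CCCC2(C)C | intermediate
28 | allenol 29 carrying a diethoxy(methyl)silyl group on the tertiary oxygen and the tert-butyldimethylsilyl group on the primary oxygen | CC(C)(C)[Si](C)(C)OC/C=C(C)/C=[C@]=C1C(C)(C)CCC[C@@]1(C)O[Si](C)(OCC)OCC | intermediate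
29 | (1R)-2-[(3E)-5-hydroxy-3-methylpenta-1,3-dien-1-ylidene]-1,3,3-trimethylcyclohexan-1-ol, S allene axis (H on C8 anti to the former oxirane oxygen) | OC/C=C(C)/C=[C@]=C1C(C)(C)CCC[C@@]1(C)O | intermediate
30 | (2E)-3-[(2R,7aR)-4,4,7a-trimethyl-2,4,5,6,7,7a-hexahydro-1-benzofuran-2-yl]but-2-en-1-ol | OC/C=C(\C)[C@H]1C=C2C(C)(C)CCC[C@@]2(C)O1 | intermediate
31 | (2E)-3-[(2R,7aR)-4,4,7a-trimethyl-2,4,5,6,7,7a-hexahydro-1-benzofuran-2-yl]but-2-enal | O=C/C=C(\C)[C@H]1C=C2C(C)(C)CCC[C@@]2(C)O1 | intermediate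
32 | (2R,7aR)-2-[(2E,4E)-5-iodopenta-2,4-dien-2-yl]-4,4,7a-trimethyl-2,4,5,6,7,7a-hexahydro-1-benzofuran | I/C=C/C=C(\C)[C@H]1C=C2C(C)(C)CCC[C@@]2(C)O1 | intermediate
33 | chlorobis(cyclopentadienyl)zirconium bonded to C13 of the hexaene formed from 17 (Zr and H14 cis) | CC1=CCCC(C)(C)[C@H]1/C=C/C(C)=C/C=C/C(C)=C/C=C/C=C(C)/[Zr](Cl)(C1C=CC=C1)C1C=CC=C1 | intermediate
34 | (5R,8R,6′R)-5,8-epoxy-5,8-dihydro-β,ε-carotene | CC1=CCCC(C)(C)[C@H]1/C=C/C(C)=C/C=C/C(C)=C/C=C/C=C(C)/C=C/C=C(\C)[C@H]1C=C2C(C)(C)CCC[C@@]2(C)O1 | target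

**Totals and risks**

Total step count: 19. Longest linear sequence: 10 steps (18 to 34 through steps 8, 9, 10, 11, 14, 15, 16, 17, 18, 19); the ionone branch has 5 steps.

Step 15. Hydride may be delivered syn to the oxirane oxygen, which would give the other allene axis and, after ring closure, the 8S ring; the copper hydride may also reduce the conjugated enyne further. The fallback sets out from 21 and returns at 30. Horner–Wadsworth–Emmons reaction of 21 with triethyl 3-methyl-4-phosphonocrotonate (LiN(SiMe3)2, THF, −78 to 0 °C) should give ethyl (2E,4E)-3-methyl-5-[(1S,6R)-2,2,6-trimethyl-7-oxabicyclo[4.1.0]heptan-1-yl]penta-2,4-dienoate F1. Acid-catalysed epoxide-to-furanoid rearrangement (catalytic p-TsOH, CHCl3) should convert it into the dihydrofuran ester with C5 retained, as the (2R,7aR) ester F2 and its (2S,7aR) epimer F3, which are separated by chromatography. Reduction of F2 with i-Bu2AlH at −78 °C gives 30.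

Step 19. Hydrozirconation may place zirconium partly on C14 or add to the polyene, and the trisubstituted alkenylmetal may couple slowly. The fallback sets out from 31 (with alane 16 made from 12 as in step 7) and returns at 34. Horner–Wadsworth–Emmons reaction of 31 with triethyl 3-methyl-4-phosphonocrotonate should give the trienoate F4, i-Bu2AlH the trienol F5, MnO2 the trienal F6 and Takai olefination (CrCl2, CHI3) the C15′ iodotetraene F7. Negishi coupling of F7 with 16 (ZnCl2, Pd(PPh3)4, THF) then forms C14′–C15′ and gives 34.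

Step 1. Excess amide base during the elimination may deprotonate the doubly allylic C6′–H, leading to racemisation or migration of the ring double bond into conjugation. The fallback sets out from 1 and returns at 3. Haloform cleavage (NaOCl, dioxane/H2O, 0 °C) should give the acrylic acid F8, LiAlH4 the allylic alcohol F9, MnO2 the enal F10, and CBr4/PPh3 the dibromodiene F11. n-BuLi at −78 °C (Corey–Fuchs, halogen–lithium exchange and 1,2-shift) then gives 3.

**Further compounds**

F1 | step 15 | ethyl (2E,4E)-3-methyl-5-[(1S,6R)-2,2,6-trimethyl-7-oxabicyclo[4.1.0]heptan-1-yl]penta-2,4-dienoate | CCOC(=O)/C=C(C)/C=C/[C@@]12O[C@]1(C)CCCC2(C)C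
F2 | step 15 | ethyl (2E)-3-[(2R,7aR)-4,4,7a-trimethyl-2,4,5,6,7,7a-hexahydro-1-benzofuran-2-yl]but-2-enoate | CCOC(=O)/C=C(\C)[C@H]1C=C2C(C)(C)CCC[C@@]2(C)O1
F3 | step 15 | ethyl (2E)-3-[(2S,7aR)-4,4,7a-trimethyl-2,4,5,6,7,7a-hexahydro-1-benzofuran-2-yl]but-2-enoate | CCOC(=O)/C=C(\C)[C@@H]1C=C2C(C)(C)CCC[C@@]2(C)O1
F4 | step 19 | ethyl (2E,4E,6E)-3-methyl-7-[(2R,7aR)-4,4,7a-trimethyl-2,4,5,6,7,7a-hexahydro-1-benzofuran-2-yl]octa-2,4,6-trienoate | CCOC(=O)/C=C(C)/C=C/C=C(\C)[C@H]1C=C2C(C)(C)CCC[C@@]2(C)O1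
F5 | step 19 | (2E,4E,6E)-3-methyl-7-[(2R,7aR)-4,4,7a-trimethyl-2,4,5,6,7,7a-hexahydro-1-benzofuran-2-yl]octa-2,4,6-trien-1-ol | OC/C=C(C)/C=C/C=C(\C)[C@H]1C=C2C(C)(C)CCC[C@@]2(C)O1
F6 | step 19 | (2E,4E,6E)-3-methyl-7-[(2R,7aR)-4,4,7a-trimethyl-2,4,5,6,7,7a-hexahydro-1-benzofuran-2-yl]octa-2,4,6-trienal | O=C/C=C(C)/C=C/C=C(\C)[C@H]1C=C2C(C)(C)CCC[C@@]2(C)O1
F7 | step 19 | (2R,7aR)-2-[(2E,4E,6E,8E)-9-iodo-6-methylnona-2,4,6,8-tetraen-2-yl]-4,4,7a-trimethyl-2,4,5,6,7,7a-hexahydro-1-benzofuran | I/C=C/C=C(C)/C=C/C=C(\C)[C@H]1C=C2C(C)(C)CCC[C@@]2(C)O1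
F8 | step 1 | (2E)-3-[(1R)-2,6,6-trimethylcyclohex-2-en-1-yl]prop-2-enoic acid | CC1=CCCC(C)(C)[C@H]1/C=C/C(=O)O
F9 | step 1 | (2E)-3-[(1R)-2,6,6-trimethylcyclohex-2-en-1-yl]prop-2-en-1-ol | CC1=CCCC(C)(C)[C@H]1/C=C/CO
F10 | step 1 | (2E)-3-[(1R)-2,6,6-trimethylcyclohex-2-en-1-yl]prop-2-enal | CC1=CCCC(C)(C)[C@H]1/C=C/C=O
F11 | step 1 | (6R)-6-[(1E)-4,4-dibromobuta-1,3-dien-1-yl]-1,5,5-trimethylcyclohex-1-ene | CC1=CCCC(C)(C)[C@H]1/C=C/C=C(Br)Br
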